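**Plan**
Retrosynthesis: cut O2–C3 of the lactone (ring B) to a methyl 2-(hept-1-ynyl)benzoate; cut C1'–C6' of ring C to an ArO–CH2–CO–CH2–CO–CH2–CO–C5H11 chain; cut C2'–C3' of that chain to an aryloxyacetamide and nonane-2,4-dione; cut O–C1' and C4–C4a back to methyl 2,4,6-trihydroxybenzoate, a bromoacetamide and 1-heptyne.
Forward: ring A is bought and its three hydroxyls are told apart (MOM on the para one, triflate then alkyne on one ortho one, the acetamide arm on the other). The triketone chain is grown on the ether oxygen, ring C is folded by aldol aromatisation and its C4' hydroxyl is methylated. Ring B is closed last by 6-endo attack of the ester on the alkyne, and the MOM group is then removed.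
Enabling feature: ring C (primed locants) carries the ether oxygen on C1', OH on C2', OMe on C4' and pentyl on C6'. This is the pattern left when a 1-aryloxyundecane-2,4,6-trione closes C1 onto the C6 carbonyl (chain C1–C6 become ring C1'–C6'; C7 is the first pentyl carbon).
Stereochemistry: the target has no stereocentre; the two stereocentres of the transient aldol adduct vanish on aromatisation.

Key step: step 6

Remark: the acetyl arm is introduced as the N-methoxy-N-methylamide rather than an ester, so that the chain extension is a single clean acyl transfer. Compounds 1, 4, 6 and 8 are taken as commercial.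

**Step 1**
Reactants: 1 methyl 2,4,6-trihydroxybenzoate
Product: 2 methyl 2,6-dihydroxy-4-(methoxymethoxy)benzoate
Conditions: MOMCl (1.05 equiv), i-Pr2NEt, CH2Cl2, 0 °C
Reagents that add atoms: chloromethyl methyl ether, COCCl
Why: Williamson-type O-alkylation (MOM protection): the 4-OH, para to the ester, is the most acidic phenol and the only one not held in a hydrogen bond to the ester, so one equivalent of the chloride should cap it and leave the two chelated ortho hydroxyls free.

**Step 2**
Reactants: 2 methyl 2,6-dihydroxy-4-(methoxymethoxy)benzoate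
Product: 3 methyl 2-hydroxy-4-(methoxymethoxy)-6-{[(trifluoromethyl)sulfonyl]oxy}benzoate
Conditions: Tf2O (1.0 equiv), pyridine, CH2Cl2, −20 → 0 °C
Reagents that add atoms: trifluoromethanesulfonic anhydride, O=S(=O)(OS(=O)(=O)C(F)(F)F)C(F)(F)F
Why: O-sulfonylation of a phenol: the two ortho hydroxyls are equivalent, and once one is triflated the other is locked in a strong hydrogen bond to the ester carbonyl and deactivated, so one equivalent of anhydride should stop at the monotriflate while pyridine buffers the medium for the MOM acetal.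

**Step 3**
Reactants: 3 methyl 2-hydroxy-4-(methoxymethoxy)-6-{[(trifluoromethyl)sulfonyl]oxy}benzoate; 4 1-heptyne
Product: 5 methyl 2-(hept-1-yn-1-yl)-6-hydroxy-4-(methoxymethoxy)benzoate
Conditions: PdCl2(PPh3)2 (5 mol%), CuI (10 mol%), Et3N, DMF, 60 °C
Reagents that add atoms: none
Why: Sonogashira coupling: the aryl triflate ortho to the ester adds readily to zerovalent palladium formed from PdCl2(PPh3)2, the copper acetylide of 1-heptyne transmetalates, and the chelated phenol on the far side of the ester is a spectator.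

**Step 4**
Reactants: 5 methyl 2-(hept-1-yn-1-yl)-6-hydroxy-4-(methoxymethoxy)benzoate; 6 2-bromo-N-methoxy-N-methylacetamide
Product: 7 methyl 2-(hept-1-yn-1-yl)-6-{2-[methoxy(methyl)amino]-2-oxoethoxy}-4-(methoxymethoxy)benzoate
Conditions: K2CO3, DMF, 50 °C
Reagents that add atoms: none
Why: Williamson ether synthesis: carbonate in DMF frees the salicylate phenoxide and the primary α-bromo amide is a fast SN2 partner, while the base is far too weak to enolise the amide, so the new arm cannot close onto the ester.

**Step 5**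
Reactants: 7 methyl 2-(hept-1-yn-1-yl)-6-{2-[methoxy(methyl)amino]-2-oxoethoxy}-4-(methoxymethoxy)benzoate; 8 nonane-2,4-dione
Product: 10 methyl 2-(hept-1-yn-1-yl)-4-(methoxymethoxy)-6-[(2,4,6-trioxoundecyl)oxy]benzoate, via dilithium nonane-2,4-dione dianion 9 (not isolated)
Conditions: 8 (2.5 equiv), LiN(i-Pr)2 (5.0 equiv), THF, −78 → 0 °C; then 7, −78 → −20 °C; aq. NH4Cl
Reagents that add atoms: none
Why: Claisen-type C-acylation of a 1,3-diketone dianion with a Weinreb amide: the second deprotonation of the diketone enolate occurs at the unhindered terminal methyl group, that carbon is the only strongly nucleophilic site of 9, the chelated tetrahedral adduct of the N-methoxy-N-methylamide survives until the quench so that one acyl group is transferred, and the twisted, electron-rich 2,6-disubstituted benzoate should not compete as an acceptor.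

**Step 6**
Reactants: 10 methyl 2-(hept-1-yn-1-yl)-4-(methoxymethoxy)-6-[(2,4,6-trioxoundecyl)oxy]benzoate
Product: 12 methyl 2-(2,4-dihydroxy-6-pentylphenoxy)-6-(hept-1-yn-1-yl)-4-(methoxymethoxy)benzoate, via cyclic aldol adduct 11 (not isolated)
Conditions: KOH (1 M aq.), MeOH, Ar, 0 °C → rt; then 1 M HCl to pH 4, 0 °C
Reagents that add atoms: none
Why: Hydroxide turns the triketone into its enolates; the carbanion at the oxygen-bearing C1' adds to the C6' ketone, the only carbonyl it can reach through a six-membered transition state, to give aldol 11, and E1cB loss of water followed by enolisation of the C2' and C4' carbonyls should deliver the resorcinol irreversibly. The closest known reaction type is the biomimetic intramolecular aldol aromatisation of 2,4,6-triketones in aqueous alkali (heptane-2,4,6-trione to orcinol), applied here to a 1-aryloxy member of the class. Ring C closes in the 6-(enolendo)-exo-trig mode, and no stereocentre survives because both stereocentres of 11 are erased on aromatisation. Two selectivities are needed and both are expected rather than proven. First, C1' and not the pentyl-side methylene C7 must be the nucleophile (attack of C7 on the C2' carbonyl would give the isomeric 4-butyl-5-(aryloxymethyl)resorcinol); the ether oxygen makes the C1' hydrogens the more acidic terminal ones, which should secure this. Second, the C1' carbanion must add to the ketone and not to the neighbouring ester in a five-membered Dieckmann closure; the much higher electrophilicity of a ketone over an electron-rich, doubly ortho-substituted benzoate should secure this, and the same hindrance should keep the methyl ester, alkyne and MOM ether intact in aqueous base at room temperature.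

**Step 7**
Reactants: 12 methyl 2-(2,4-dihydroxy-6-pentylphenoxy)-6-(hept-1-yn-1-yl)-4-(methoxymethoxy)benzoate
Product: 13 methyl 2-(hept-1-yn-1-yl)-6-(2-hydroxy-4-methoxy-6-pentylphenoxy)-4-(methoxymethoxy)benzoate
Conditions: MeI (1.05 equiv), K2CO3 (1.1 equiv), acetone, 0 °C → rt
Reagents that add atoms: iodomethane, CI
Why: Williamson O-methylation under steric control: the C4' hydroxyl is flanked by two ring hydrogens, whereas the C2' hydroxyl sits beside the crowded diaryl ether and can hydrogen-bond to the ether oxygen or the ester of ring A, so one equivalent of iodomethane with a mild base should alkylate C4'–OH first.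

**Step 8**
Reactants: 13 methyl 2-(hept-1-yn-1-yl)-6-(2-hydroxy-4-methoxy-6-pentylphenoxy)-4-(methoxymethoxy)benzoate
Product: 14 8-(2-hydroxy-4-methoxy-6-pentylphenoxy)-6-(methoxymethoxy)-3-pentyl-1H-isochromen-1-one
Conditions: AuCl3 (5 mol%), MeCN–H2O (20:1), 50 °C
Reagents that add atoms: water, O
Why: Gold-catalysed 6-endo-dig oxycyclisation of an o-alkynylbenzoate: AuCl3 activates the alkyne, the ester carbonyl oxygen attacks the distal pentyl-bearing alkyne carbon (favoured over 5-exo for an alkyl-substituted alkyne on an electron-rich benzoate), water adds to the resulting 1-methoxyisochromenylium ion and methanol is expelled, and protodeauration releases the isocoumarin.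

**Step 9**
Reactants: 14 8-(2-hydroxy-4-methoxy-6-pentylphenoxy)-6-(methoxymethoxy)-3-pentyl-1H-isochromen-1-one
Product: 15 6-hydroxy-8-(2-hydroxy-4-methoxy-6-pentylphenoxy)-3-pentyl-1H-isochromen-1-one (NP-007099)
Conditions: HCl (2 M in MeOH), 40 °C
Reagents that add atoms: none
Why: Acid-catalysed acetal exchange (MOM cleavage): protonation of the aryl methoxymethyl ether and capture of the oxocarbenium ion by methanol frees the C6 phenol, and the lactone, the diaryl ether and the aryl methyl ether are stable to methanolic HCl.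

**Compound list**
1 | methyl 2,4,6-trihydroxybenzoate | COC(=O)c1c(O)cc(O)cc1O | starting material
2 | methyl 2,6-dihydroxy-4-(methoxymethoxy)benzoate | COCOc1cc(O)c(C(=O)OC)c(O)c1 | intermediate
3 | methyl 2-hydroxy-4-(methoxymethoxy)-6-{[(trifluoromethyl)sulfonyl]oxy}benzoate | COCOc1cc(O)c(C(=O)OC)c(OS(=O)(=O)C(F)(F)F)c1 | intermediate
4 | 1-heptyne | CCCCCC#C | starting material
5 | methyl 2-(hept-1-yn-1-yl)-6-hydroxy-4-(methoxymethoxy)benzoate | CCCCCC#Cc1cc(OCOC)cc(O)c1C(=O)OC | intermediate
6 | 2-bromo-N-methoxy-N-methylacetamide | CON(C)C(=O)CBr | starting material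
7 | methyl 2-(hept-1-yn-1-yl)-6-{2-[methoxy(methyl)amino]-2-oxoethoxy}-4-(methoxymethoxy)benzoate | CCCCCC#Cc1cc(OCOC)cc(OCC(=O)N(C)OC)c1C(=O)OC | intermediate
8 | nonane-2,4-dione | CCCCCC(=O)CC(C)=O | starting material
9 | dilithium nonane-2,4-dione dianion (terminal dienolate, not isolated) | [Li+].[Li+].C=C([O-])C=C([O-])CCCCC | intermediate
10 | methyl 2-(hept-1-yn-1-yl)-4-(methoxymethoxy)-6-[(2,4,6-trioxoundecyl)oxy]benzoate (key-step precursor) | CCCCCC#Cc1cc(OCOC)cc(OCC(=O)CC(=O)CC(=O)CCCCC)c1C(=O)OC | intermediate
11 | methyl 2-(hept-1-yn-1-yl)-6-[(2-hydroxy-4,6-dioxo-2-pentylcyclohexyl)oxy]-4-(methoxymethoxy)benzoate (cyclic aldol adduct, diastereomer mixture, not isolated) | CCCCCC1(O)CC(=O)CC(=O)C1Oc1cc(OCOC)cc(C#CCCCCC)c1C(=O)OC | intermediate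
12 | methyl 2-(2,4-dihydroxy-6-pentylphenoxy)-6-(hept-1-yn-1-yl)-4-(methoxymethoxy)benzoate (key-step product) | CCCCCC#Cc1cc(OCOC)cc(Oc2c(O)cc(O)cc2CCCCC)c1C(=O)OC | intermediate
13 | methyl 2-(hept-1-yn-1-yl)-6-(2-hydroxy-4-methoxy-6-pentylphenoxy)-4-(methoxymethoxy)benzoate | CCCCCC#Cc1cc(OCOC)cc(Oc2c(O)cc(OC)cc2CCCCC)c1C(=O)OC | intermediate
14 | 8-(2-hydroxy-4-methoxy-6-pentylphenoxy)-6-(methoxymethoxy)-3-pentyl-1H-isochromen-1-one | CCCCCc1cc2cc(OCOC)cc(Oc3c(O)cc(OC)cc3CCCCC)c2c(=O)o1 | intermediate
15 | 6-hydroxy-8-(2-hydroxy-4-methoxy-6-pentylphenoxy)-3-pentyl-1H-isochromen-1-one (NP-007099) | CCCCCc1cc2cc(O)cc(Oc3c(O)cc(OC)cc3CCCCC)c2c(=O)o1 | target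

Total step count: 9. Longest linear sequence: 9 steps (1 → 15); compounds 4, 6 and 8 enter as purchased reagents.

**Steps most likely to fail**

Step 6. The C1' carbanion may not do what ring C needs: the aldol may run in the reverse sense from the pentyl-side methylene, or the carbanion may be drained into a five-membered Dieckmann closure on the ortho ester. The fallback sets out from 5 and returns at 13; it brings ring C in as a preformed carbocycle and aromatises it by dehydrogenation. Commercial 5-pentylcyclohexane-1,3-dione (CCCCCC1CC(=O)CC(=O)C1) is converted with MeOH and catalytic TsOH into 3-methoxy-5-pentylcyclohex-2-en-1-one F1. Its kinetic enolate (LiN(i-Pr)2, THF, −78 °C), which forms at C6, is brominated with N-bromosuccinimide to 6-bromo-3-methoxy-5-pentylcyclohex-2-en-1-one F2. Phenol 5 displaces the bromide (K2CO3, acetone) to give methyl 2-(hept-1-yn-1-yl)-6-[(4-methoxy-2-oxo-6-pentylcyclohex-3-en-1-yl)oxy]-4-(methoxymethoxy)benzoate F3. Dehydrogenation with DDQ in dioxane should aromatise the ring to 13. The C4' methoxyl is then in place from the enol ether, so this detour also avoids step 7.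

Step 7. Methylation may fail to tell the two ring C hydroxyls apart and give both monoethers and the diether. The fallback sets out from 12 and returns at 15; it separates the hydroxyls with a bulky silyl group before any methylation. i-Pr3SiCl and imidazole in DMF should silylate only the open C4' hydroxyl, giving methyl 2-(hept-1-yn-1-yl)-6-{2-hydroxy-6-pentyl-4-[(triisopropylsilyl)oxy]phenoxy}-4-(methoxymethoxy)benzoate F4. MOMCl and i-Pr2NEt then cap the C2' hydroxyl to give methyl 2-(hept-1-yn-1-yl)-4-(methoxymethoxy)-6-{2-(methoxymethoxy)-6-pentyl-4-[(triisopropylsilyl)oxy]phenoxy}benzoate F5. Bu4NF in THF frees the C4' phenol, methyl 2-(hept-1-yn-1-yl)-6-[4-hydroxy-2-(methoxymethoxy)-6-pentylphenoxy]-4-(methoxymethoxy)benzoate F6. MeI and K2CO3 give methyl 2-(hept-1-yn-1-yl)-6-[4-methoxy-2-(methoxymethoxy)-6-pentylphenoxy]-4-(methoxymethoxy)benzoate F7. AuCl3 in wet MeCN closes ring B to 8-[4-methoxy-2-(methoxymethoxy)-6-pentylphenoxy]-6-(methoxymethoxy)-3-pentyl-1H-isochromen-1-one F8, and methanolic HCl removes both MOM groups to give 15.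

Step 5. Proton transfer from the acidic OCH2 group of amide 7 to the strongly basic dianion may outrun addition, returning the amide or letting its enolate close on the ester. The fallback sets out from 7 and returns at 10; it replaces the acylation by aldol addition to an aldehyde followed by oxidation. i-Bu2AlH (THF, −78 °C) reduces the Weinreb amide to methyl 2-(hept-1-yn-1-yl)-4-(methoxymethoxy)-6-(2-oxoethoxy)benzoate F9. Dianion 9 adds to this aldehyde at −78 °C, where carbonyl addition is much faster than enolisation, to give racemic methyl 2-(hept-1-yn-1-yl)-6-[(2-hydroxy-4,6-dioxoundecyl)oxy]-4-(methoxymethoxy)benzoate F10. Dess–Martin periodinane (CH2Cl2, NaHCO3) oxidises the secondary alcohol to triketone 10.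

**Further compounds**
F1 | step 6 | 3-methoxy-5-pentylcyclohex-2-en-1-one | CCCCCC1CC(=O)C=C(OC)C1
F2 | step 6 | 6-bromo-3-methoxy-5-pentylcyclohex-2-en-1-one | CCCCCC1CC(OC)=CC(=O)C1Br
F3 | step 6 | methyl 2-(hept-1-yn-1-yl)-6-[(4-methoxy-2-oxo-6-pentylcyclohex-3-en-1-yl)oxy]-4-(methoxymethoxy)benzoate | CCCCCC#Cc1cc(OCOC)cc(OC2C(=O)C=C(OC)CC2CCCCC)c1C(=O)OC
F4 | step 7 | methyl 2-(hept-1-yn-1-yl)-6-{2-hydroxy-6-pentyl-4-[(triisopropylsilyl)oxy]phenoxy}-4-(methoxymethoxy)benzoate | CCCCCC#Cc1cc(OCOC)cc(Oc2c(O)cc(O[Si](C(C)C)(C(C)C)C(C)C)cc2CCCCC)c1C(=O)OC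
F5 | step 7 | methyl 2-(hept-1-yn-1-yl)-4-(methoxymethoxy)-6-{2-(methoxymethoxy)-6-pentyl-4-[(triisopropylsilyl)oxy]phenoxy}benzoate | CCCCCC#Cc1cc(OCOC)cc(Oc2c(OCOC)cc(O[Si](C(C)C)(C(C)C)C(C)C)cc2CCCCC)c1C(=O)OC
F6 | step 7 | methyl 2-(hept-1-yn-1-yl)-6-[4-hydroxy-2-(methoxymethoxy)-6-pentylphenoxy]-4-(methoxymethoxy)benzoate | CCCCCC#Cc1cc(OCOC)cc(Oc2c(OCOC)cc(O)cc2CCCCC)c1C(=O)OC
F7 | step 7 | methyl 2-(hept-1-yn-1-yl)-6-[4-methoxy-2-(methoxymethoxy)-6-pentylphenoxy]-4-(methoxymethoxy)benzoate | CCCCCC#Cc1cc(OCOC)cc(Oc2c(OCOC)cc(OC)cc2CCCCC)c1C(=O)OC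
F8 | step 7 | 8-[4-methoxy-2-(methoxymethoxy)-6-pentylphenoxy]-6-(methoxymethoxy)-3-pentyl-1H-isochromen-1-one | CCCCCc1cc2cc(OCOC)cc(Oc3c(OCOC)cc(OC)cc3CCCCC)c2c(=O)o1
F9 | step 5 | methyl 2-(hept-1-yn-1-yl)-4-(methoxymethoxy)-6-(2-oxoethoxy)benzoate | CCCCCC#Cc1cc(OCOC)cc(OCC=O)c1C(=O)OC
F10 | step 5 | methyl 2-(hept-1-yn-1-yl)-6-[(2-hydroxy-4,6-dioxoundecyl)oxy]-4-(methoxymethoxy)benzoate (racemic) | CCCCCC#Cc1cc(OCOC)cc(OCC(O)CC(=O)CC(=O)CCCCC)c1C(=O)OC
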